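The constants used here were set for the occasion; the rest is arithmetic.

- Time is what separates theta from zeta: one charge, stopped at 25 min or at 12 min.

| setting | theta | zeta |
|---|---|---|
| free monomer | 0.020 M | 0.020 M |
| transfer agent | 0.200 mM | 0.200 mM |
| protic impurity | 0.400 mM | 0.400 mM |
| initiator | 0.40 mM | 0.40 mM |
| time | 25 min | 12 min |

    free monomer + initiator → living end + monomer in chains (k1 = 180 /M/min)
    free monomer + living end → monomer in chains + living end, rate k2*[living end]*[free monomer] (k2 = 340 /M/min)
    living end + transfer agent → dead chain (k3 = 10000 /M/min)
    protic impurity + free monomer → quenched substrate (k4 = 7200 /M/min)
    initiator → spent initiator (k5 = 4.6 × 10⁻⁴ /min)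

- the average divides the monomer in chains by the number of chains begun, living and dead together
- run time (theta): 25 min

- which of the two ends with the longer chains by the average number of monomer units in a chain (chains begun, living or dead) ("neither" if they lie within 10%) (theta / zeta / neither)
- average number of monomer units in a chain (chains begun, living or dead) at the end, theta
- average number of monomer units in a chain (chains begun, living or dead) at the end, zeta

- From above: protic impurity takes free monomer with a half-life of 0.24 min, shorter than the 9.6 min of initiation, so I book 0.0196 M for the chains.
- Initiator, with free monomer held at its charge, has a half-life of 0.193 min by step 1, far shorter than the 25 h of its own decay, so I count 0.40 mM of chains begun, and the ceiling is 49.0 units per chain.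
- Letting every begun end grow through the run tightens this to 47.4 for theta and 39.4 for zeta.
- From below: transfer agent is the limiting reagent of the killing step, smaller than the initiator charge, and with transfer agent as charged the living end has a half-life of 0.35 min, hardly any of theta's run, so I count 0.200 mM of surviving living ends.
- My clock is the decade time, the time in which the surviving living ends, acting pseudo-first-order, cut [free monomer] by one power of ten: 33.8 min.
- Theta runs 0.740 of a decade and zeta 0.355, which puts the lower edge at 40.0 for theta and 27.3 for zeta.
- The doomed ends go with that half-life of 0.35 min, far shorter than the decade time, so I commit to the lower edge, and the ratio of 1.47 clears the margin, so theta has the longer chains.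
- The forecast says theta, with 40.2 for theta and 27.8 for zeta, on the ground that “the transfer agent kills half of them”. Both values stand inside my brackets, just above the lower edge.
- The flask gives theta, with 40.2 for theta and 27.8 for zeta.
- In theta the living end has a half-life of 0.35 min against transfer agent as charged, far shorter than the decade time of 33.8 min, and at 12.5 min [living end] reads 2.00 × 10⁻⁴ M beside 2.00 × 10⁻⁴ M of dead chain. The decade time gives 17.9% of the charge as free monomer in theta at 25 min, and theta holds 18%. For the neighbour flask, theta read at 15 min, it gives 35.3% and an average of 31.3; that flask holds 34.6% and averages 31.7.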